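The runs come from a simulation for substances that don't exist; noise was put on by code.

Follow the intermediate rather than the substrate, and read from it the one rate that carries the product.

in all of them: substrate 10 mM

| flask | solid reagent | temperature | remark | time |
|---|---|---|---|---|
| teal | 27 mM | 110 °C | run made earlier |  |
| delta | 18.0 mM | 110 °C |  | 4.0 min |
| beta | 18.0 mM | 135 °C |  | 4.0 min |
| theta | 18.0 mM |  | at 135 °C until 50 s, from then on at 85 °C | 4.0 min |
| alpha | 18.0 mM | 85 °C |  | 4.0 min |

- teal (time / s: product / %, substrate / %): 10.0: 0.2, 93.6; 12.0: 0.1, 90.4; 20.0: 0.5, 81.7; 30.0: 2.5, 72.1; 50.0: 6.5, 57.6; 80.0: 12.7, 46.7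

(scatter of a reading: 0.5 percentage points)

- the flask with the highest amount of product, in percent of the substrate charged ("all alike" if they lie within 1.5 percentage points) (delta / beta / theta / alpha / all alike)
- final product, as a percentage of the substrate charged, in delta
- final product, as a percentage of the substrate charged, in beta
- final product, as a percentage of the substrate charged, in theta
- final product, as a percentage of the substrate charged, in alpha

- solid, in amounts per volume of the solution: solid reagent
- the numbers in the tables scatter with a standard deviation of 0.5 percentage points
- at the start none of the solid reagent is in solution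
- a reading or a percentage of product counts all its forms, free or not
- the earlier runs do not show what temperature does; that part of a forecast is a guess

In the teal run, count whatever is neither substrate nor product as intermediate: 35.9 % of the charge at 50.0 s, 40.6 % at 80.0 s. Teal's substrate leaves at 0.0119 s⁻¹ of the charge between 10.0 s and 20.0 s, but at 0.00363 s⁻¹ between 50.0 s and 80.0 s, slower by a factor of 3.28. Mean substrate falls by a factor of 1.68 between those spans. Read the remaining 1.95 as the first step nearing balance.

Now divide teal's product pace over that last span by the mean intermediate. This gives the hand-over constant, the fraction of the intermediate that becomes product each second, 0.00540 s⁻¹: a first-order rate constant for the last step, read with the scatter of the readings.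

Take the first step as balanced from 80.0 s on. Substrate and intermediate then form one pool, and teal's readings at 80.0 s give the intermediate a share 46.5 % of it. So each second 0.00251 s⁻¹ of the pool turns to product. Assume delta's smaller solid charge feeds as teal's did, and that delta stands at teal's readings at 80.0 s; the teal run does not test this. Over the remaining 160 s, delta's pool shrinks by a factor of 0.669, which puts delta at 41.6 %. Temperature stays a guess, so I reckon delta and no other flask.

The forecast, which holds that “the later slowdown suggests reagent supply limits the first step”, names beta and gives 40 % for delta, below my figure, with 88 % for beta, 35 % for theta and 5 % for alpha.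

The flasks give 46.2 % in delta, 95.0 % in beta, 39.7 % in theta and 6.04 % in alpha, so beta leads, as forecast.

    substrate + partner ⇌ intermediate (K = 240 L mol⁻¹, k = 4.30 L mol⁻¹ s⁻¹, Ea = 54.0 kJ mol⁻¹, ΔH = −5.00 kJ mol⁻¹)
    intermediate → product (k = 0.00580 s⁻¹, Ea = 96.0 kJ mol⁻¹)
    partner + product ⇌ idle adduct, settled at all times (K = 450 L mol⁻¹, ΔH = 4.00 kJ mol⁻¹)
    solid reagent ⇌ partner, rate k4*(cs4 - [partner]) while solid is left; crystals form when [partner] > cs4 (solubility = 5.80 mM, k = 0.0900 s⁻¹)
    (constants at 110 °C)

Put the hand-over constant on delta: between 2.00 min and 4.00 min the mean of its intermediate at those two times, 34.5 %, reckons to 22 percentage points, and delta gained 24 points. Alpha, read the same way, gives 7.30 × 10⁻⁴ s⁻¹ at 85 °C. The neighbouring flask is theta left until 15 min. The mean of its intermediate at 4.00 min and at 15.0 min is 30.7 %, so the cold constant reckons 15 points on top of theta's 39.7 %, reaching 54.5 %; that flask stands at 54.2 %.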